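**Retrosynthetic overview**
- Feature: in ring A the carbon C2 (OMe) has the ether carbon C1 on one side, Br on its other ortho carbon C3, and Br on its para carbon C5. A 2-aryloxyphenol acquires exactly this pattern on dibromination, and a 2-aryloxyphenol is a 2-aryloxycyclohexanone less four hydrogens.
- Disconnections, backwards: C6–Br of ring B (ortho to OH); ring B OH from CHO (Baeyer–Villiger, formate cleavage); OMe from OH; ring A with C3–Br and C5–Br from a cyclohexanone ring with Br2; the O–C1 bond by SN2 of a salicylaldehyde phenoxide on 2-chlorocyclohexanone.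
- Rings: ring B is bought as an arene carrying two of its bromines and a formyl group as the masked hydroxyl. Ring A is bought as a saturated six-membered ketone and becomes aromatic in step 2. No ring is closed anywhere in the route.
- The crowded ether oxygen, flanked on ring B by two substituents, is bonded to an sp3 carbon first, so no aryl–oxygen coupling is required.

Key step: step 2

Remark: the target has no stereocentre. Compounds 2, 3 and 4 are racemic at the ring carbon next to the carbonyl, and that centre is erased in step 2.

Step 1
Reactants: 1 3,5-dibromosalicylaldehyde; 2 2-chlorocyclohexanone (racemic)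
Product: 4 racemic 3,5-dibromo-2-[(2-oxocyclohexyl)oxy]benzaldehyde, via 2-iodocyclohexanone 3 (not isolated)
Conditions: K2CO3 (1.0 equiv), KI (0.2 equiv), DMF, 50 °C; aq NH4Cl work-up
Reagents that add atoms: none
Why: This is a Williamson-type SN2 O-alkylation at a carbon activated by the neighbouring carbonyl and accelerated by Finkelstein exchange to iodide 3; the acidic phenol consumes the single equivalent of K2CO3 at once, so only phenoxide and KHCO3 remain, which are too weakly basic to start an intramolecular aldol addition of the α-aryloxy ketone to the aldehyde, and the new stereocentre forms racemic and is erased in step 2.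

Step 2
Reactants: 4 racemic 3,5-dibromo-2-[(2-oxocyclohexyl)oxy]benzaldehyde
Product: 7 3,5-dibromo-2-(3,5-dibromo-2-hydroxyphenoxy)benzaldehyde, via aryloxycyclohexenone 5 (not isolated), via unbrominated aryloxyphenol 6 (not isolated)
Conditions: Br2 (4.4 equiv, in portions), HBr (cat.), dry AcOH, dark, 20 → 85 °C, N2 sweep; aq NaHSO3
Reagents that add atoms: bromine, BrBr
Why: HBr-catalysed enolisation and α-bromination of the ketone (at the carbon that bears the aryloxy group or at the CH2 on the other side of the carbonyl), followed by loss of HBr on warming, should give enone 5, and a second bromination of its dienol with a second loss of HBr gives a cyclohexadienone that tautomerises to phenol 6. The reaction type is the classical brominative aromatisation of cyclohexanones (bromination–dehydrobromination), followed in the same flask by ordinary electrophilic bromination of the liberated phenol. No ring is closed and no stereocentre is made; the one stereocentre of racemic 4 is erased. The step needs site selectivity in ring A, and the new hydroxyl at C2 secures it: its para carbon C5 and its only free ortho carbon C3 are the activated sites, the other ortho carbon C1 holds the ether oxygen, and an α-bromine that survives aromatisation also ends at C3, so the pathways converge on 7. It also needs selectivity between the rings, which ring B secures by being deactivated by the formyl group and two bromines; both carbons ortho to its ether oxygen are substituted, so acid-induced cyclodehydration to a tetrahydrodibenzofuran is also shut off. Dry AcOH, darkness and portionwise Br2 should keep the aldehyde C–H from being oxidised, and the N2 sweep removes HBr before it can cleave the α-keto ether.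

Step 3
Reactants: 7 3,5-dibromo-2-(3,5-dibromo-2-hydroxyphenoxy)benzaldehyde
Product: 8 3,5-dibromo-2-(3,5-dibromo-2-methoxyphenoxy)benzaldehyde
Conditions: MeI (1.5 equiv, charged first), K2CO3 (1.2 equiv), DMF, 0 → 20 °C
Reagents that add atoms: iodomethane, CI
Why: This is a Williamson O-methylation of an acidic 2,4-dibromophenol-type hydroxyl; MeI is present before the base and the temperature is kept low, so the phenoxide should be trapped before it can attack the ipso carbon of ring B (Smiles rearrangement), and the aldehyde has no α-hydrogen.

Step 4
Reactants: 8 3,5-dibromo-2-(3,5-dibromo-2-methoxyphenoxy)benzaldehyde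
Product: 9 3,5-dibromo-2-(3,5-dibromo-2-methoxyphenoxy)phenyl formate
Conditions: mCPBA (2 equiv), CH2Cl2, 40 °C
Reagents that add atoms: 3-chloroperoxybenzoic acid, O=C(OO)c1cccc(Cl)c1
Why: In this Baeyer–Villiger oxidation of an aromatic aldehyde the aryl group should migrate in the Criegee adduct rather than hydride, because the ether oxygen ortho to the migrating carbon donates into it and both bromines are only meta to it, as is usual for 2-aryloxy- and 2-alkoxybenzaldehydes.

Step 5
Reactants: 9 3,5-dibromo-2-(3,5-dibromo-2-methoxyphenoxy)phenyl formate
Product: 10 3,5-dibromo-2-(3,5-dibromo-2-methoxyphenoxy)phenol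
Conditions: HCl (cat.), MeOH, 20 °C
Reagents that add atoms: none
Why: This is an acid-catalysed transesterification of a very labile aryl formate, in which no phenoxide is generated and the aryl bromides, the methyl ether and the diaryl ether are inert.

Step 6
Reactants: 10 3,5-dibromo-2-(3,5-dibromo-2-methoxyphenoxy)phenol
Product: 11 2,3,5-tribromo-6-(3,5-dibromo-2-methoxyphenoxy)phenol (target)
Conditions: NBS (1.0 equiv, slow addition), iPr2NH (0.2 equiv), CH2Cl2, 0 °C, dark
Reagents that add atoms: N-bromosuccinimide, O=C1CCC(=O)N1Br
Why: This is an amine-mediated ortho-selective electrophilic bromination of a phenol: NBS and iPr2NH form N-bromodiisopropylamine, which hydrogen-bonds to the phenolic OH and delivers bromine to the only free ortho carbon C6 of ring B, while the para carbon C4 is shielded by two flanking bromines and ring A, a dibrominated anisole ring, is too deactivated to compete.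

**Compound list**
1 | 3,5-dibromosalicylaldehyde | O=Cc1cc(Br)cc(Br)c1O | starting material
2 | 2-chlorocyclohexanone (racemic) | O=C1CCCCC1Cl | starting material
3 | 2-iodocyclohexanone (racemic, not isolated) | O=C1CCCCC1I | intermediate
4 | 3,5-dibromo-2-[(2-oxocyclohexyl)oxy]benzaldehyde (racemic) | O=Cc1cc(Br)cc(Br)c1OC1CCCCC1=O | intermediate
5 | 3,5-dibromo-2-[(6-oxocyclohex-1-en-1-yl)oxy]benzaldehyde (not isolated) | O=Cc1cc(Br)cc(Br)c1OC1=CCCCC1=O | intermediate
6 | 3,5-dibromo-2-(2-hydroxyphenoxy)benzaldehyde (not isolated) | O=Cc1cc(Br)cc(Br)c1Oc1ccccc1O | intermediate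
7 | 3,5-dibromo-2-(3,5-dibromo-2-hydroxyphenoxy)benzaldehyde | O=Cc1cc(Br)cc(Br)c1Oc1cc(Br)cc(Br)c1O | intermediate
8 | 3,5-dibromo-2-(3,5-dibromo-2-methoxyphenoxy)benzaldehyde | COc1c(Br)cc(Br)cc1Oc1c(Br)cc(Br)cc1C=O | intermediate
9 | 3,5-dibromo-2-(3,5-dibromo-2-methoxyphenoxy)phenyl formate | COc1c(Br)cc(Br)cc1Oc1c(Br)cc(Br)cc1OC=O | intermediate
10 | 3,5-dibromo-2-(3,5-dibromo-2-methoxyphenoxy)phenol | COc1c(Br)cc(Br)cc1Oc1c(Br)cc(Br)cc1O | intermediate
11 | 2,3,5-tribromo-6-(3,5-dibromo-2-methoxyphenoxy)phenol | COc1c(Br)cc(Br)cc1Oc1c(Br)cc(Br)c(Br)c1O | target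

Total step count: 6
Longest linear sequence: 6

**Steps most likely to fail**

**1. Step 2.**
- What may go wrong:
  - HBr may cleave the α-keto ether, or the enol ether stage may solvolyse, with loss of the aryloxy group.
  - The reaction may stall at polybrominated ketones that do not shed HBr.
  - Bromine may add at the β-carbon of the enone stage, which would place a halogen on C6 of ring A.
  - The aldehyde C–H may be oxidised.
- Fallback (sets out from 1, comes back at 8): ring A is taken from an aromatic building block, and the diaryl ether is made by nucleophilic aromatic substitution.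
  - Compound 1 is methylated (MeI, K2CO3, DMF) to 3,5-dibromo-2-methoxybenzaldehyde F1.
  - F1 is oxidised with mCPBA (CH2Cl2) to 3,5-dibromo-2-methoxyphenyl formate F2, which is methanolysed (HCl cat., MeOH) to 3,5-dibromo-2-methoxyphenol F3.
  - The phenoxide of F3 then displaces fluoride from bought 3,5-dibromo-2-fluorobenzaldehyde F4 (K2CO3, DMAc, 100 °C) to give 8. The fluorine-bearing carbon is activated by the ortho formyl group and fluorine is small enough for attack between two substituents.

**2. Step 1.**
- What may go wrong:
  - Substitution by a weakly nucleophilic, doubly ortho-substituted phenoxide may be slow.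
  - Base may induce intramolecular aldol addition of the α-carbon of the product to the aldehyde.
  - Compound 2 may lose HCl.
- Fallback (sets out from 1, comes back at 4): the C–O bond is made by epoxide opening, so that base never meets the keto aldehyde.
  - Compound 1 is heated with bought cyclohexene oxide F5 (K2CO3 cat., DMF, 100 °C). Anti opening should give racemic trans-3,5-dibromo-2-[(2-hydroxycyclohexyl)oxy]benzaldehyde F6.
  - Oxidation of the secondary alcohol with Dess–Martin periodinane (CH2Cl2, 20 °C), which leaves the aldehyde untouched, gives 4.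

**3. Step 6.**
- What may go wrong: site selectivity between C6 and C4 of ring B may be poor, and bromination may continue to a fully substituted ring B.
- Fallback (sets out from 2, comes back at 11): the third bromine of ring B is installed before the ether is made, at a stage where its position is unambiguous.
  - Bought 2-bromo-6-hydroxybenzaldehyde F7 is dibrominated ortho and para to its hydroxyl (Br2, AcOH, 20 °C) to 2,3,5-tribromo-6-hydroxybenzaldehyde F8, which takes the place of 1.
  - Alkylation with 2 as in step 1 gives racemic 2,3,5-tribromo-6-[(2-oxocyclohexyl)oxy]benzaldehyde F9.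
  - Br2 in AcOH as in step 2 gives 2,3,5-tribromo-6-(3,5-dibromo-2-hydroxyphenoxy)benzaldehyde F10.
  - MeI and K2CO3 give 2,3,5-tribromo-6-(3,5-dibromo-2-methoxyphenoxy)benzaldehyde F11.
  - mCPBA gives 2,3,5-tribromo-6-(3,5-dibromo-2-methoxyphenoxy)phenyl formate F12, and acid methanolysis gives 11 without any late bromination.

**Further compounds**
F1 | step 2 | 3,5-dibromo-2-methoxybenzaldehyde | COc1c(Br)cc(Br)cc1C=O
F2 | step 2 | 3,5-dibromo-2-methoxyphenyl formate | COc1c(Br)cc(Br)cc1OC=O
F3 | step 2 | 3,5-dibromo-2-methoxyphenol | COc1c(Br)cc(Br)cc1O
F4 | step 2 | 3,5-dibromo-2-fluorobenzaldehyde (bought) | O=Cc1cc(Br)cc(Br)c1F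
F5 | step 1 | cyclohexene oxide (bought, meso) | C1CCC2OC2C1
F6 | step 1 | trans-3,5-dibromo-2-[(2-hydroxycyclohexyl)oxy]benzaldehyde (racemic, one enantiomer drawn) | O=Cc1cc(Br)cc(Br)c1O[C@@H]1CCCC[C@H]1O
F7 | step 6 | 2-bromo-6-hydroxybenzaldehyde (bought) | O=Cc1c(Br)cccc1O
F8 | step 6 | 2,3,5-tribromo-6-hydroxybenzaldehyde | O=Cc1c(Br)c(Br)cc(Br)c1O
F9 | step 6 | 2,3,5-tribromo-6-[(2-oxocyclohexyl)oxy]benzaldehyde (racemic) | O=Cc1c(Br)c(Br)cc(Br)c1OC1CCCCC1=O
F10 | step 6 | 2,3,5-tribromo-6-(3,5-dibromo-2-hydroxyphenoxy)benzaldehyde | O=Cc1c(Br)c(Br)cc(Br)c1Oc1cc(Br)cc(Br)c1O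
F11 | step 6 | 2,3,5-tribromo-6-(3,5-dibromo-2-methoxyphenoxy)benzaldehyde | COc1c(Br)cc(Br)cc1Oc1c(Br)cc(Br)c(Br)c1C=O
F12 | step 6 | 2,3,5-tribromo-6-(3,5-dibromo-2-methoxyphenoxy)phenyl formate | COc1c(Br)cc(Br)cc1Oc1c(Br)cc(Br)c(Br)c1OC=O
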